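The route rests on cutting the C4–C4a bond of ring C. Because prenyl occupies C8, C4a is the only free carbon ortho to O1 on ring A, and it is activated by O1 and by the oxygens at C5 and C7; an acyl group tethered through O1–C2–C3 can therefore close the pyranone only there. One intramolecular Friedel–Crafts acylation forms C4–C4a and ring C while C2 and C3 stay as set. The precursor is a (2R,3R)-2-acetoxy-3-aryl-3-aryloxypropanoic acid, made by SN2 opening of a (2R,3S)-glycidate at its benzylic carbon with 3,5-dimethoxy-2-prenylphenol; the ring B hydroxyl is carried as an acetate.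

Key step: step 10

Remark: positions are given in flavanone numbering (O1, C2, C3, C4, C4a, C5 to C8, C8a; ring B primed), and both hydroxyl groups that pass through the ring closure are carried as acetates, so that ring B is electron-poor when the acyl cation is generated and one deacylation frees both.

Step 1
Reactants: 1 3,5-dimethoxyphenol; 2 3-chloro-3-methylbut-1-yne
Product: 3 1,3-dimethoxy-5-[(2-methylbut-3-yn-2-yl)oxy]benzene
Conditions: DBU, CuCl2·2H2O (1 mol%), MeCN, 0 °C
Reagents that add atoms: none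
Why: Copper-catalysed O-alkylation of a phenol with a tertiary propargylic chloride is the standard entry to aryl 1,1-dimethylpropargyl ethers and forms no stereocentre.

Step 2
Reactants: 3 1,3-dimethoxy-5-[(2-methylbut-3-yn-2-yl)oxy]benzene
Product: 4 1,3-dimethoxy-5-[(2-methylbut-3-en-2-yl)oxy]benzene
Conditions: H2 (1 atm), Pd/CaCO3 poisoned with Pb(OAc)2, quinoline, EtOAc, rt
Reagents that add atoms: none
Why: Semihydrogenation of a terminal alkyne over lead-poisoned palladium (Lindlar reduction) stops at the alkene and leaves the aryl ether alone.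

Step 3
Reactants: 4 1,3-dimethoxy-5-[(2-methylbut-3-en-2-yl)oxy]benzene
Product: 5 3,5-dimethoxy-2-(3-methylbut-2-en-1-yl)phenol
Conditions: PhNEt2, 170 °C, argon
Reagents that add atoms: none
Why: Aromatic Claisen rearrangement, a [3,3] shift that turns the 1,1-dimethylallyl ether into an ortho prenyl group; the two ortho carbons of 4 are equivalent by symmetry, so one phenol should form, and the basic solvent holds back acid-induced chroman formation.

Step 4
Reactants: 6 isovanillin (3-hydroxy-4-methoxybenzaldehyde)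
Product: 7 3-(allyloxy)-4-methoxybenzaldehyde
Conditions: allyl bromide, K2CO3, DMF, rt
Reagents that add atoms: allyl bromide, C=CCBr
Why: Williamson ether synthesis on the only acidic hydroxyl group.

Step 5
Reactants: 7 3-(allyloxy)-4-methoxybenzaldehyde
Product: 8 methyl (E)-3-[3-(allyloxy)-4-methoxyphenyl]prop-2-enoate
Conditions: (MeO)2P(O)CH2CO2Me, NaH, THF, 0 °C to rt
Reagents that add atoms: trimethyl phosphonoacetate, COC(=O)CP(=O)(OC)OC
Why: Horner–Wadsworth–Emmons olefination of an aromatic aldehyde with a stabilised phosphonate anion gives the (E)-enoate.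

Step 6
Reactants: 8 methyl (E)-3-[3-(allyloxy)-4-methoxyphenyl]prop-2-enoate
Product: 9 methyl (2R,3S)-3-[3-(allyloxy)-4-methoxyphenyl]oxirane-2-carboxylate
Conditions: Y(O-iPr)3/6,6'-[oxybis(ethylene)dioxy]biphenyl-2,2'-diol (single antipode)/Ph3As=O (1:1:1, 10 mol%), t-BuOOH in decane, 4 Å MS, THF, rt
Reagents that add atoms: tert-butyl hydroperoxide, CC(C)(C)OO
Why: Catalytic asymmetric nucleophilic epoxidation of a β-aryl enoate (conjugate addition of yttrium-bound tert-butylperoxide, then closure with loss of tert-butoxide) sets both oxirane carbons at once, trans from the (E)-alkene and with the face chosen by the chiral biphenyldiolate, whose antipode giving the (2R,3S) epoxide is fixed in a trial run since both are available; a nucleophilic oxidant does not touch the allyl ether alkene.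

Step 7
Reactants: 9 methyl (2R,3S)-3-[3-(allyloxy)-4-methoxyphenyl]oxirane-2-carboxylate; 5 3,5-dimethoxy-2-(3-methylbut-2-en-1-yl)phenol
Product: 10 methyl (2R,3R)-3-[3-(allyloxy)-4-methoxyphenyl]-3-[3,5-dimethoxy-2-(3-methylbut-2-en-1-yl)phenoxy]-2-hydroxypropanoate
Conditions: 5 (1.3 equiv), Cs2CO3 (0.3 equiv), DMF, 50 °C
Reagents that add atoms: none
Why: Base-mediated SN2 opening of an aryl oxirane by a phenoxide: the phenoxide attacks the benzylic C3 of the trans-glycidate (C2, next to the ester, is the less reactive oxirane carbon) anti to the ring oxygen, so C3 is inverted from S to R while C2 stays R, and the absence of any Lewis or protic acid keeps the opening from drifting towards a 4-methoxybenzylic cation.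

Step 8
Reactants: 10 methyl (2R,3R)-3-[3-(allyloxy)-4-methoxyphenyl]-3-[3,5-dimethoxy-2-(3-methylbut-2-en-1-yl)phenoxy]-2-hydroxypropanoate
Product: 12 (2R,3R)-3-[3,5-dimethoxy-2-(3-methylbut-2-en-1-yl)phenoxy]-2-hydroxy-3-(3-hydroxy-4-methoxyphenyl)propanoic acid, via phenol methyl ester 11 (not isolated)
Conditions: Pd(PPh3)4 (2 mol%), K2CO3, MeOH, rt to 40 °C; then LiOH, H2O–THF, 0 °C to rt; 1 M HCl to pH 3 at 0 °C
Reagents that add atoms: lithium hydroxide, [Li+].[OH-]
Why: Tsuji–Trost-type deallylation (zerovalent palladium ionises the aryl allyl ether and methoxide takes the allyl group) followed in the same flask by saponification of the methyl ester; carbonate and hydroxide at room temperature are too weak to deprotonate C2, so neither stereocentre is at risk, and the prenyl group offers palladium no leaving group.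

Step 9
Reactants: 12 (2R,3R)-3-[3,5-dimethoxy-2-(3-methylbut-2-en-1-yl)phenoxy]-2-hydroxy-3-(3-hydroxy-4-methoxyphenyl)propanoic acid
Product: 14 (2R,3R)-2-acetoxy-3-(3-acetoxy-4-methoxyphenyl)-3-[3,5-dimethoxy-2-(3-methylbut-2-en-1-yl)phenoxy]propanoic acid, via mixed acetic anhydride 13 (not isolated)
Conditions: Ac2O, pyridine, 0 °C to rt; then H2O, rt
Reagents that add atoms: acetic anhydride, CC(=O)OC(C)=O
Why: Acetylation of the phenol and the secondary alcohol with Ac2O/pyridine; the carboxyl group is acetylated as well to the mixed anhydride 13, which water cleaves back to the acid while the aryl and alkyl acetates remain.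

Step 10
Reactants: 14 (2R,3R)-2-acetoxy-3-(3-acetoxy-4-methoxyphenyl)-3-[3,5-dimethoxy-2-(3-methylbut-2-en-1-yl)phenoxy]propanoic acid
Product: 16 (2R,3R)-2-(3-acetoxy-4-methoxyphenyl)-5,7-dimethoxy-8-(3-methylbut-2-en-1-yl)-4-oxochroman-3-yl acetate, via acid chloride 15 (not isolated)
Conditions: Me2C=C(Cl)NMe2 (1.2 equiv), CH2Cl2, 0 °C to rt; then 2,6-di-tert-butyl-4-methylpyridine, SnCl4 (2.5 equiv), −78 to −40 °C; NaHCO3 (aq) at −78 °C
Reagents that add atoms: none
Why: The chloroenamine turns the acid into the acid chloride without releasing HCl, and SnCl4 then generates an acyl cation equivalent that attacks C4a of ring A; loss of the proton to the hindered pyridine restores the arene and leaves the chroman-4-one. The closest known reaction type is the intramolecular Friedel–Crafts acylation of 3-aryloxypropanoic acids and their chlorides to chroman-4-ones. Ring C closes as a six-membered ring by 6-exo-trig attack of the arene carbon on the acyl carbon. No stereocentre is formed: C2 and C3 come unchanged from 14, because no enolising base is present and the C2–O1 bond is not expected to ionise at −78 °C, its cation being disfavoured by the 3'-acetoxy group and the acyl-bearing neighbour. The step needs site selectivity on ring A, preference over ring B and survival of the prenyl alkene: C8 is blocked by prenyl and C6 cannot be reached by the tether, so C4a (ortho to O1 and the 5-methoxy group, para to the 7-methoxy group) is the only site; ring B has only an acetoxy group para to C6' and would have to close a strained five-membered ketone; and the medium holds no free protic acid.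

Step 11
Reactants: 16 (2R,3R)-2-(3-acetoxy-4-methoxyphenyl)-5,7-dimethoxy-8-(3-methylbut-2-en-1-yl)-4-oxochroman-3-yl acetate
Product: 17 (2R,3R)-2-(3-acetoxy-4-methoxyphenyl)-5-hydroxy-7-methoxy-8-(3-methylbut-2-en-1-yl)-4-oxochroman-3-yl acetate
Conditions: MgI2·OEt2 (3 equiv), THF, 60 °C; 1 M HCl, Na2S2O3 (aq)
Reagents that add atoms: none
Why: Chelation-controlled ether cleavage: magnesium bridges the C4 carbonyl and the 5-methoxy oxygen and iodide removes that methyl group by SN2, a reagent known for 5-O-demethylation of 8-prenylflavanones, so the 7- and 4'-methyl ethers, the acetates and the prenyl group (which has no free ortho hydroxyl to cyclise onto) should stay.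

Step 12
Reactants: 17 (2R,3R)-2-(3-acetoxy-4-methoxyphenyl)-5-hydroxy-7-methoxy-8-(3-methylbut-2-en-1-yl)-4-oxochroman-3-yl acetate
Product: 18 (2R,3R)-3,5-dihydroxy-2-(3-hydroxy-4-methoxyphenyl)-7-methoxy-8-(3-methylbut-2-en-1-yl)chroman-4-one (CNP0302743.1)
Conditions: HCl (0.3 M) in MeOH, 0 to 30 °C, argon
Reagents that add atoms: none
Why: Acid-catalysed transesterification to methanol frees the 3'-phenol and the C3 hydroxyl without base, so enolisation at C3, ring opening and air oxidation of the hydroxychromanone are not invited, and dilute methanolic HCl is tolerated by a prenyl group that lacks an ortho hydroxyl.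

Compound list
1 | 3,5-dimethoxyphenol | COc1cc(O)cc(OC)c1 | starting material
2 | 3-chloro-3-methylbut-1-yne | CC(C)(Cl)C#C | starting material
3 | 1,3-dimethoxy-5-[(2-methylbut-3-yn-2-yl)oxy]benzene | COc1cc(OC)cc(OC(C)(C)C#C)c1 | intermediate
4 | 1,3-dimethoxy-5-[(2-methylbut-3-en-2-yl)oxy]benzene | COc1cc(OC)cc(OC(C)(C)C=C)c1 | intermediate
5 | 3,5-dimethoxy-2-(3-methylbut-2-en-1-yl)phenol | COc1cc(O)c(CC=C(C)C)c(OC)c1 | intermediate
6 | isovanillin (3-hydroxy-4-methoxybenzaldehyde) | COc1ccc(C=O)cc1O | starting material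
7 | 3-(allyloxy)-4-methoxybenzaldehyde | COc1ccc(C=O)cc1OCC=C | intermediate
8 | methyl (E)-3-[3-(allyloxy)-4-methoxyphenyl]prop-2-enoate | COC(=O)/C=C/c1ccc(OC)c(OCC=C)c1 | intermediate
9 | methyl (2R,3S)-3-[3-(allyloxy)-4-methoxyphenyl]oxirane-2-carboxylate | COC(=O)[C@@H]1O[C@H]1c1ccc(OC)c(OCC=C)c1 | intermediate
10 | methyl (2R,3R)-3-[3-(allyloxy)-4-methoxyphenyl]-3-[3,5-dimethoxy-2-(3-methylbut-2-en-1-yl)phenoxy]-2-hydroxypropanoate | COc1ccc([C@@H](Oc2cc(OC)cc(OC)c2CC=C(C)C)[C@@H](O)C(=O)OC)cc1OCC=C | intermediate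
11 | phenol methyl ester: methyl (2R,3R)-3-[3,5-dimethoxy-2-(3-methylbut-2-en-1-yl)phenoxy]-2-hydroxy-3-(3-hydroxy-4-methoxyphenyl)propanoate | COc1ccc([C@@H](Oc2cc(OC)cc(OC)c2CC=C(C)C)[C@@H](O)C(=O)OC)cc1O | intermediate
12 | (2R,3R)-3-[3,5-dimethoxy-2-(3-methylbut-2-en-1-yl)phenoxy]-2-hydroxy-3-(3-hydroxy-4-methoxyphenyl)propanoic acid | COc1ccc([C@@H](Oc2cc(OC)cc(OC)c2CC=C(C)C)[C@@H](O)C(O)=O)cc1O | intermediate
13 | mixed acetic anhydride: acetic (2R,3R)-2-acetoxy-3-(3-acetoxy-4-methoxyphenyl)-3-[3,5-dimethoxy-2-(3-methylbut-2-en-1-yl)phenoxy]propanoic anhydride | COc1ccc([C@@H](Oc2cc(OC)cc(OC)c2CC=C(C)C)[C@@H](OC(C)=O)C(=O)OC(C)=O)cc1OC(C)=O | intermediate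
14 | (2R,3R)-2-acetoxy-3-(3-acetoxy-4-methoxyphenyl)-3-[3,5-dimethoxy-2-(3-methylbut-2-en-1-yl)phenoxy]propanoic acid | COc1ccc([C@@H](Oc2cc(OC)cc(OC)c2CC=C(C)C)[C@@H](OC(C)=O)C(O)=O)cc1OC(C)=O | intermediate
15 | acid chloride: (2R,3R)-2-acetoxy-3-(3-acetoxy-4-methoxyphenyl)-3-[3,5-dimethoxy-2-(3-methylbut-2-en-1-yl)phenoxy]propanoyl chloride | COc1ccc([C@@H](Oc2cc(OC)cc(OC)c2CC=C(C)C)[C@@H](OC(C)=O)C(Cl)=O)cc1OC(C)=O | intermediate
16 | (2R,3R)-2-(3-acetoxy-4-methoxyphenyl)-5,7-dimethoxy-8-(3-methylbut-2-en-1-yl)-4-oxochroman-3-yl acetate | COc1ccc([C@H]2Oc3c(CC=C(C)C)c(OC)cc(OC)c3C(=O)[C@@H]2OC(C)=O)cc1OC(C)=O | intermediate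
17 | (2R,3R)-2-(3-acetoxy-4-methoxyphenyl)-5-hydroxy-7-methoxy-8-(3-methylbut-2-en-1-yl)-4-oxochroman-3-yl acetate | COc1ccc([C@H]2Oc3c(CC=C(C)C)c(OC)cc(O)c3C(=O)[C@@H]2OC(C)=O)cc1OC(C)=O | intermediate
18 | (2R,3R)-3,5-dihydroxy-2-(3-hydroxy-4-methoxyphenyl)-7-methoxy-8-(3-methylbut-2-en-1-yl)chroman-4-one | COc1ccc([C@H]2Oc3c(CC=C(C)C)c(OC)cc(O)c3C(=O)[C@@H]2O)cc1O | target

Total step count: 12.
Longest linear sequence: 9 steps (steps 4 to 12 from isovanillin; the phenol branch, steps 1 to 3, joins at step 7 and is equally long).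

Steps most likely to fail

Step 10. Before the arene attacks, the Lewis acid may ionise the C2–O1 bond with help from the neighbouring acetate (loss of the ring A phenol, or epimerisation at C2), or HCl may add to the prenyl alkene. The fallback sets out from 5 and 9 and comes back at 16; it makes the two bonds of ring C in the opposite order. Phenol 5 is protected as the methoxymethyl ether F1 (MOMCl, i-Pr2NEt, CH2Cl2). Glycidate 9 is converted into the N-methoxy-N-methylamide F2 (MeNHOMe·HCl, i-PrMgCl, THF, −20 °C). F1 is lithiated with n-BuLi at the carbon between the acetal oxygen and the neighbouring methoxy group and added to F2 at −78 °C, which should give the epoxy ketone F3, in which C4–C4a already exists. Methanolic HCl then removes the acetal and the freed phenol opens the oxirane at its benzylic carbon. This is the known acid cyclisation of 2'-hydroxychalcone epoxides, in which C3 is kept and C2 settles trans, and it gives the 3'-O-allyl flavanonol F4. Deallylation with Pd(PPh3)4/K2CO3/MeOH gives the diol F5, and Ac2O/pyridine returns 16.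

Step 7. The phenoxide may attack the ester carbonyl or act as a base, or the opening may take on carbocation character at the 4-methoxybenzylic carbon so that inversion is incomplete. The fallback sets out from 9 and comes back at 12; it takes the ester out of play before the ether is made. NaBH4 in MeOH at 0 °C reduces 9 to the epoxy alcohol F6. The sodium salt of 5 in aqueous NaOH/dioxane at 70 °C opens F6 at the benzylic carbon with inversion, as in the known preparation of 3-aryl-3-aryloxypropane-1,2-diols from aryl glycidols, giving the diol F7. TEMPO/PhI(OAc)2 in MeCN–H2O oxidises only the primary alcohol and gives the hydroxy acid F8. Pd(PPh3)4/K2CO3/MeOH then removes the allyl group and gives 12.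

Step 6. Conjugate addition of the peroxide to this electron-rich enoate may be slow, and the face selectivity may fall short. The fallback sets out from 7 and comes back at 9; it replaces asymmetric catalysis by resolution. Darzens condensation of 7 with methyl chloroacetate and NaOMe in MeOH gives the racemic trans-glycidate F9. A lipase (the Serratia marcescens enzyme used on the 4-methoxyphenyl analogue) hydrolyses the (2S,3R)-ester to the glycidic acid F10, which is washed out as its salt, and leaves 9.

Further compounds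
F1 | step 10 | 1,5-dimethoxy-3-(methoxymethoxy)-2-(3-methylbut-2-en-1-yl)benzene | COCOc1cc(OC)cc(OC)c1CC=C(C)C
F2 | step 10 | (2R,3S)-3-[3-(allyloxy)-4-methoxyphenyl]-N-methoxy-N-methyloxirane-2-carboxamide | CON(C)C(=O)[C@@H]1O[C@H]1c1ccc(OC)c(OCC=C)c1
F3 | step 10 | [(2R,3S)-3-[3-(allyloxy)-4-methoxyphenyl]oxiran-2-yl][4,6-dimethoxy-2-(methoxymethoxy)-3-(3-methylbut-2-en-1-yl)phenyl]methanone | COCOc1c(CC=C(C)C)c(OC)cc(OC)c1C(=O)[C@@H]1O[C@H]1c1ccc(OC)c(OCC=C)c1
F4 | step 10 | (2R,3R)-2-[3-(allyloxy)-4-methoxyphenyl]-3-hydroxy-5,7-dimethoxy-8-(3-methylbut-2-en-1-yl)chroman-4-one | COc1ccc([C@H]2Oc3c(CC=C(C)C)c(OC)cc(OC)c3C(=O)[C@@H]2O)cc1OCC=C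
F5 | step 10 | (2R,3R)-3-hydroxy-2-(3-hydroxy-4-methoxyphenyl)-5,7-dimethoxy-8-(3-methylbut-2-en-1-yl)chroman-4-one | COc1ccc([C@H]2Oc3c(CC=C(C)C)c(OC)cc(OC)c3C(=O)[C@@H]2O)cc1O
F6 | step 7 | [(2S,3S)-3-[3-(allyloxy)-4-methoxyphenyl]oxiran-2-yl]methanol | OC[C@@H]1O[C@H]1c1ccc(OC)c(OCC=C)c1
F7 | step 7 | (2S,3R)-3-[3-(allyloxy)-4-methoxyphenyl]-3-[3,5-dimethoxy-2-(3-methylbut-2-en-1-yl)phenoxy]propane-1,2-diol | COc1ccc([C@@H](Oc2cc(OC)cc(OC)c2CC=C(C)C)[C@@H](O)CO)cc1OCC=C
F8 | step 7 | (2R,3R)-3-[3-(allyloxy)-4-methoxyphenyl]-3-[3,5-dimethoxy-2-(3-methylbut-2-en-1-yl)phenoxy]-2-hydroxypropanoic acid | COc1ccc([C@@H](Oc2cc(OC)cc(OC)c2CC=C(C)C)[C@@H](O)C(O)=O)cc1OCC=C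
F9 | step 6 | racemic methyl trans-3-[3-(allyloxy)-4-methoxyphenyl]oxirane-2-carboxylate (both enantiomers written) | COC(=O)[C@@H]1O[C@H]1c1ccc(OC)c(OCC=C)c1.COC(=O)[C@H]1O[C@@H]1c1ccc(OC)c(OCC=C)c1
F10 | step 6 | (2S,3R)-3-[3-(allyloxy)-4-methoxyphenyl]oxirane-2-carboxylic acid | OC(=O)[C@H]1O[C@@H]1c1ccc(OC)c(OCC=C)c1
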